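**Strategy.** Atoms are numbered along the chain from the hydroxymethyl carbon (C1). The route rests on cutting the CH2–CH2 link C4–C5 between the two oxiranes. C5 hangs on the CH carbon (C6) of the cis-trisubstituted C6/C7 oxirane, so that half is a 2,3-epoxy alcohol in disguise. Sharpless epoxidation of a neryl-type Z-allylic alcohol sets C6/C7, and its triflate makes C5 a primary electrophile with the ring already in place. The key step displaces this triflate with the γ-carbon of the methyl acetoacetate dianion. The resulting β-keto ester is converted stereospecifically (Z-enol phosphate, Me2CuLi, DIBAL-H) into the E-allylic alcohol for the second Sharpless epoxidation (C2/C3).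

Key step: step 6

Remark on numbering and stereochemistry: C1 (CH2OH), C2/C3 (terminal oxirane, C3 quaternary), C4, C5, C6/C7 (internal oxirane, C7 quaternary), C8, C9, C10=C11, C12 (carbinol), C13, C14 (=CH2), C15 (isopropyl CH). The internal oxirane has C5 and C8 cis (from a Z-alkene); the terminal one has C1 and C4 trans (from an E-alkene). Compounds 1, 4, 12, (+)-Ipc2BOMe and D-(−)-diethyl tartrate are assumed to be commercial.

Step 1
Reactants: 1 neryl acetate
Product: 3 (2Z,6E)-3,7-dimethyl-8-oxoocta-2,6-dien-1-yl acetate, via 8-hydroxyneryl acetate 2 (not isolated)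
Conditions: SeO2 (cat.), t-BuOOH, salicylic acid (cat.), CH2Cl2, rt; then crude mixture, MnO2, CH2Cl2, rt
Reagents that add atoms: tert-butyl hydroperoxide, CC(C)(C)OO (terminal oxidant; oxygen delivered through catalytic SeO2, O=[Se]=O)
Why: Riley-type SeO2 allylic oxidation (ene reaction, then [2,3]-sigmatropic shift) should attack the (E)-methyl of the electron-rich terminal alkene, the Z-alkene being deactivated by its allylic acetate, and MnO2 should converge the allylic alcohol/aldehyde mixture on the (E)-enal.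

Step 2
Reactants: 3 (2Z,6E)-3,7-dimethyl-8-oxoocta-2,6-dien-1-yl acetate; 4 2,3-dimethylbut-1-ene
Product: 8 (2Z,6E,8R)-8-hydroxy-3,7,11-trimethyl-10-methylidenedodeca-2,6-dien-1-yl acetate, via 2-isopropylallylpotassium 5 (not isolated), via B-(2-isopropylallyl)diisopinocampheylborane 6 (not isolated), via O-boryl adduct 7 (not isolated)
Conditions: 4, n-BuLi, KOt-Bu, THF, −78 → −45 °C; (+)-Ipc2BOMe [from (−)-α-pinene], −78 °C; BF3·OEt2; 3, −78 °C; then HOCH2CH2NH2, rt
Reagents that add atoms: none
Why: Schlosser metalation of 4 at the allylic CH3 and transfer to boron give a Brown allylborane whose chair Zimmerman–Traxler transition state should deliver the 2-isopropylallyl group to the Re face of the aldehyde (the sense of the (−)-α-pinene-derived reagent), setting C12 as R, while the acetate is spared at −78 °C and in the ethanolamine work-up.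

Step 3
Reactants: 8 (2Z,6E,8R)-8-hydroxy-3,7,11-trimethyl-10-methylidenedodeca-2,6-dien-1-yl acetate
Product: 9 the C12 tert-butyldimethylsilyl ether of 8
Conditions: TBSCl, imidazole, DMF, rt
Reagents that add atoms: tert-butyldimethylsilyl chloride, CC(C)(C)[Si](C)(C)Cl
Why: Standard Corey silylation masks the secondary allylic alcohol, which would otherwise itself be a substrate for the two later Sharpless epoxidations.

Step 4
Reactants: 9 silyl ether acetate
Product: 10 (2Z,6E,8R)-8-[(tert-butyldimethylsilyl)oxy]-3,7,11-trimethyl-10-methylidenedodeca-2,6-dien-1-ol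
Conditions: K2CO3 (cat.), MeOH, 0 °C → rt
Reagents that add atoms: none
Why: Base-catalysed transesterification should remove the primary allylic acetate without affecting the TBS ether or the Z-alkene geometry.

Step 5
Reactants: 10 Z-allylic alcohol
Product: 11 (2R,3S)-epoxy alcohol (C6/C7 oxirane, C5 hydroxymethyl)
Conditions: Ti(OiPr)4 (cat.), D-(−)-diethyl tartrate (cat.), t-BuOOH, 4 Å MS, CH2Cl2, −20 °C
Reagents that add atoms: tert-butyl hydroperoxide, CC(C)(C)OO
Why: Katsuki–Sharpless asymmetric epoxidation acts only on the free allylic alcohol and, with D-(−)-tartrate on the Z-alkene, should give the cis-oxirane with C6 R and C7 S (the mirror-image sense of L-(+)-tartrate with nerol).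

Step 6
Reactants: 11 (2R,3S)-epoxy alcohol; 12 methyl acetoacetate
Product: 15 methyl 5-[(2R,3S)-oxiranyl]-3-oxopentanoate (β-keto ester carrying the C6/C7 oxirane), via epoxy triflate 13 (not isolated), via methyl acetoacetate dianion 14 (not isolated)
Conditions: 11, Tf2O, 2,6-lutidine, CH2Cl2, −78 °C (cold wash, crude triflate used at once); 12, NaH then n-BuLi, THF, 0 °C; triflate added at −78 °C, → −40 °C; aq. NH4Cl
Reagents that add atoms: none
Why: The γ-carbanion (C4) of dianion 14, its most basic and nucleophilic site, displaces the primary triflate at C5 in an SN2 reaction, so the C4–C5 bond forms with the C6/C7 oxirane already in place. The closest known reaction types are the Weiler γ-alkylation of acetoacetate dianions with primary electrophiles and the alkylation of carbanions with triflates of Sharpless 2,3-epoxy alcohols. No ring is closed and no stereocentre is formed; C6 and C7 keep the configuration set in step 5 because the reacting carbon is the exocyclic CH2 and not a ring carbon. The step needs displacement at C5 over oxirane opening, and γ- over α-alkylation. The triflate reacts at −78 °C, where the secondary and quaternary oxirane carbons are inert without a Lewis acid. In the dianion only the terminal carbanion alkylates, and the remaining β-keto ester enolate is too weak a nucleophile to attack the oxirane before the cold quench.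

Step 7
Reactants: 15 β-keto ester
Product: 16 (Z)-enol diethyl phosphate of 15
Conditions: NaH, Et2O, 0 °C; ClP(O)(OEt)2
Reagents that add atoms: diethyl chlorophosphate, CCOP(=O)(Cl)OCC
Why: O-phosphorylation of the chelated (Z)-sodium enolate (Weiler protocol) should fix the enol geometry with the phosphate cis to the ester.

Step 8
Reactants: 16 (Z)-enol phosphate
Product: 17 methyl (2E)-3-methyl-5-[(2R,3S)-oxiranyl]pent-2-enoate
Conditions: Me2CuLi (from MeLi, CuI), Et2O, −78 → −45 °C
Reagents that add atoms: lithium dimethylcuprate, [Li+].C[Cu-]C (made from methyllithium, [Li]C, and CuI)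
Why: Cuprate addition–elimination on the β-phosphoryloxy enoate proceeds with retention, so the new methyl ends up cis to the ester and C2=C3 should be E; the trisubstituted oxirane is inert to Me2CuLi at this temperature.

Step 9
Reactants: 17 E-enoate
Product: 18 (2E)-3-methyl-5-[(2R,3S)-oxiranyl]pent-2-en-1-ol
Conditions: DIBAL-H, CH2Cl2, −78 °C; Rochelle salt work-up
Reagents that add atoms: none
Why: 1,2-Reduction of the enoate by DIBAL-H at −78 °C should give the E-allylic alcohol without conjugate reduction or hydride opening of the oxirane.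

Step 10
Reactants: 18 E-allylic alcohol
Product: 19 bis-epoxide, C12 silyl ether of the target
Conditions: Ti(OiPr)4 (cat.), D-(−)-diethyl tartrate (cat.), t-BuOOH, 4 Å MS, CH2Cl2, −20 °C
Reagents that add atoms: tert-butyl hydroperoxide, CC(C)(C)OO
Why: The second Katsuki–Sharpless epoxidation, directed by the C1 hydroxyl and reagent-controlled by D-(−)-tartrate, should give the (2R,3R) trans-oxirane from the E-alkene (the mirror-image sense of L-(+)-tartrate with geraniol); the C10=C11 and C14 alkenes have no free allylic OH.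

Step 11
Reactants: 19 bis-epoxide silyl ether
Product: 20 target (CNP0156678.1)
Conditions: TBAF, AcOH, THF, 0 °C → rt
Reagents that add atoms: none
Why: Fluoride-induced Si–O cleavage, buffered with acetic acid so that the 2,3-epoxy alcohol is not exposed to base (Payne rearrangement), should release C12–OH and give the target.

**Compound list**

1 | neryl acetate, (2Z)-3,7-dimethylocta-2,6-dien-1-yl acetate | CC(C)=CCC/C(C)=C\COC(C)=O | starting material
2 | (2Z,6E)-8-hydroxy-3,7-dimethylocta-2,6-dien-1-yl acetate (8-hydroxyneryl acetate) | OC/C(C)=C/CC/C(C)=C\COC(C)=O | intermediate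
3 | (2Z,6E)-3,7-dimethyl-8-oxoocta-2,6-dien-1-yl acetate | O=C/C(C)=C/CC/C(C)=C\COC(C)=O | intermediate
4 | 2,3-dimethylbut-1-ene | C=C(C)C(C)C | starting material
5 | 2-isopropylallylpotassium, (3-methyl-2-methylidenebutyl)potassium | [K+].[CH2-]C(=C)C(C)C | intermediate
6 | B-(3-methyl-2-methylidenebutyl)diisopinocampheylborane, Ipc groups from (−)-α-pinene | C=C(CB([C@H]1C[C@H]2C[C@@H]([C@@H]1C)C2(C)C)[C@H]1C[C@H]2C[C@@H]([C@@H]1C)C2(C)C)C(C)C | intermediate
7 | O-diisopinocampheylboryl adduct (borinate ester) of 8 | C=C(C[C@@H](OB([C@H]1C[C@H]2C[C@@H]([C@@H]1C)C2(C)C)[C@H]1C[C@H]2C[C@@H]([C@@H]1C)C2(C)C)/C(C)=C/CC/C(C)=C\COC(C)=O)C(C)C | intermediate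
8 | (2Z,6E,8R)-8-hydroxy-3,7,11-trimethyl-10-methylidenedodeca-2,6-dien-1-yl acetate | C=C(C[C@@H](O)/C(C)=C/CC/C(C)=C\COC(C)=O)C(C)C | intermediate
9 | (2Z,6E,8R)-8-[(tert-butyldimethylsilyl)oxy]-3,7,11-trimethyl-10-methylidenedodeca-2,6-dien-1-yl acetate | C=C(C[C@@H](O[Si](C)(C)C(C)(C)C)/C(C)=C/CC/C(C)=C\COC(C)=O)C(C)C | intermediate
10 | (2Z,6E,8R)-8-[(tert-butyldimethylsilyl)oxy]-3,7,11-trimethyl-10-methylidenedodeca-2,6-dien-1-ol | C=C(C[C@@H](O[Si](C)(C)C(C)(C)C)/C(C)=C/CC/C(C)=C\CO)C(C)C | intermediate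
11 | [(2R,3S)-3-{(3E,5R)-5-[(tert-butyldimethylsilyl)oxy]-4,8-dimethyl-7-methylidenenon-3-en-1-yl}-3-methyloxiran-2-yl]methanol | C=C(C[C@@H](O[Si](C)(C)C(C)(C)C)/C(C)=C/CC[C@]1(C)O[C@@H]1CO)C(C)C | intermediate
12 | methyl acetoacetate (methyl 3-oxobutanoate) | COC(=O)CC(C)=O | starting material
13 | [(2R,3S)-3-{(3E,5R)-5-[(tert-butyldimethylsilyl)oxy]-4,8-dimethyl-7-methylidenenon-3-en-1-yl}-3-methyloxiran-2-yl]methyl trifluoromethanesulfonate | C=C(C[C@@H](O[Si](C)(C)C(C)(C)C)/C(C)=C/CC[C@]1(C)O[C@@H]1COS(=O)(=O)C(F)(F)F)C(C)C | intermediate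
14 | sodium lithium dianion of methyl acetoacetate | [Na+].[Li+].[CH2-]C(=O)[CH-]C(=O)OC | intermediate
15 | methyl 5-[(2R,3S)-3-{(3E,5R)-5-[(tert-butyldimethylsilyl)oxy]-4,8-dimethyl-7-methylidenenon-3-en-1-yl}-3-methyloxiran-2-yl]-3-oxopentanoate | C=C(C[C@@H](O[Si](C)(C)C(C)(C)C)/C(C)=C/CC[C@]1(C)O[C@@H]1CCC(=O)CC(=O)OC)C(C)C | intermediate
16 | methyl (2Z)-3-[(diethoxyphosphoryl)oxy]-5-[(2R,3S)-3-{(3E,5R)-5-[(tert-butyldimethylsilyl)oxy]-4,8-dimethyl-7-methylidenenon-3-en-1-yl}-3-methyloxiran-2-yl]pent-2-enoate | C=C(C[C@@H](O[Si](C)(C)C(C)(C)C)/C(C)=C/CC[C@]1(C)O[C@@H]1CC/C(OP(=O)(OCC)OCC)=C/C(=O)OC)C(C)C | intermediate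
17 | methyl (2E)-5-[(2R,3S)-3-{(3E,5R)-5-[(tert-butyldimethylsilyl)oxy]-4,8-dimethyl-7-methylidenenon-3-en-1-yl}-3-methyloxiran-2-yl]-3-methylpent-2-enoate | C=C(C[C@@H](O[Si](C)(C)C(C)(C)C)/C(C)=C/CC[C@]1(C)O[C@@H]1CC/C(C)=C/C(=O)OC)C(C)C | intermediate
18 | (2E)-5-[(2R,3S)-3-{(3E,5R)-5-[(tert-butyldimethylsilyl)oxy]-4,8-dimethyl-7-methylidenenon-3-en-1-yl}-3-methyloxiran-2-yl]-3-methylpent-2-en-1-ol | C=C(C[C@@H](O[Si](C)(C)C(C)(C)C)/C(C)=C/CC[C@]1(C)O[C@@H]1CC/C(C)=C/CO)C(C)C | intermediate
19 | [(2R,3R)-3-(2-{(2R,3S)-3-[(3E,5R)-5-[(tert-butyldimethylsilyl)oxy]-4,8-dimethyl-7-methylidenenon-3-en-1-yl]-3-methyloxiran-2-yl}ethyl)-3-methyloxiran-2-yl]methanol | C=C(C[C@@H](O[Si](C)(C)C(C)(C)C)/C(C)=C/CC[C@]1(C)O[C@@H]1CC[C@@]1(C)O[C@@H]1CO)C(C)C | intermediate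
20 | [(2R,3R)-3-(2-{(2R,3S)-3-[(3E,5R)-5-hydroxy-4,8-dimethyl-7-methylidenenon-3-en-1-yl]-3-methyloxiran-2-yl}ethyl)-3-methyloxiran-2-yl]methanol (CNP0156678.1) | C=C(C[C@@H](O)/C(C)=C/CC[C@]1(C)O[C@@H]1CC[C@@]1(C)O[C@@H]1CO)C(C)C | target

**Totals.** Total step count: 11. Longest linear sequence: 11 steps (1 → 20); 4 and 12 enter as commercial reagents.

**Steps most likely to fail**

1. Step 6 (key coupling). The strongly basic, ambident dianion may attack or eliminate at the oxirane, or react at its α-carbon, instead of displacing cleanly at C5. The fallback sets out from 11 (through the same triflate 13) and returns at 18, replacing steps 6–9. The triflate is alkylated with 3-lithio-1-(trimethylsilyl)propyne (n-BuLi on 1-(trimethylsilyl)propyne, THF, −78 °C), a non-enolate propargylic carbanion, to give silylalkyne F1. K2CO3/MeOH gives terminal alkyne F2, and n-BuLi/paraformaldehyde gives propargylic alcohol F3. Hydroxyl-directed trans-hydroalumination with Red-Al followed by I2 gives (Z)-3-iodoallylic alcohol F4. Me2CuLi replaces iodine by methyl with retention and should give 18.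

2. Step 7 (enol phosphate). While the sodium enolate of 15 waits for the chlorophosphate it may open the oxirane intramolecularly (5-exo attack of C2 on C6), or O-phosphorylation may lose Z-control. The fallback sets out from 15 and returns at 17, also replacing step 8. Brief biphasic triflation (Tf2O, saturated aqueous LiOH, toluene, 5 °C), in which the chelated lithium enolate is trapped as it forms, should give (Z)-enol triflate F5. Pd-catalysed Suzuki–Miyaura methylation (trimethylboroxine, Pd(dppf)Cl2, K2CO3, THF, 60 °C) proceeds with retention and should give 17.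

3. Step 2 (asymmetric allylation). Metalation of 4 may not be fully regioselective, and the 2-branched allylborane may give insufficient facial selectivity with the α-branched enal. The fallback sets out from 5 and 3 and returns at 8. The allylpotassium 5 is quenched with Bu3SnCl to give tributyl(2-isopropylallyl)stannane F6, which is purified by distillation. It is then added to 3 under catalytic Keck conditions ((R)-BINOL, Ti(OiPr)4, 4 Å MS, CH2Cl2, −20 °C; KF work-up), where the chiral Lewis acid rather than a stoichiometric borane should control Re-face attack and give 8.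

Further compounds
F1 | step 6 | trimethyl{4-[(2R,3S)-3-{(3E,5R)-5-[(tert-butyldimethylsilyl)oxy]-4,8-dimethyl-7-methylidenenon-3-en-1-yl}-3-methyloxiran-2-yl]but-1-yn-1-yl}silane | C=C(C[C@@H](O[Si](C)(C)C(C)(C)C)/C(C)=C/CC[C@]1(C)O[C@@H]1CCC#C[Si](C)(C)C)C(C)C
F2 | step 6 | (2R,3S)-2-(but-3-yn-1-yl)-3-{(3E,5R)-5-[(tert-butyldimethylsilyl)oxy]-4,8-dimethyl-7-methylidenenon-3-en-1-yl}-3-methyloxirane | C=C(C[C@@H](O[Si](C)(C)C(C)(C)C)/C(C)=C/CC[C@]1(C)O[C@@H]1CCC#C)C(C)C
F3 | step 6 | 5-[(2R,3S)-3-{(3E,5R)-5-[(tert-butyldimethylsilyl)oxy]-4,8-dimethyl-7-methylidenenon-3-en-1-yl}-3-methyloxiran-2-yl]pent-2-yn-1-ol | C=C(C[C@@H](O[Si](C)(C)C(C)(C)C)/C(C)=C/CC[C@]1(C)O[C@@H]1CCC#CCO)C(C)C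
F4 | step 6 | (2Z)-3-iodo-5-[(2R,3S)-3-{(3E,5R)-5-[(tert-butyldimethylsilyl)oxy]-4,8-dimethyl-7-methylidenenon-3-en-1-yl}-3-methyloxiran-2-yl]pent-2-en-1-ol | C=C(C[C@@H](O[Si](C)(C)C(C)(C)C)/C(C)=C/CC[C@]1(C)O[C@@H]1CC/C(I)=C/CO)C(C)C
F5 | step 7 | methyl (2Z)-5-[(2R,3S)-3-{(3E,5R)-5-[(tert-butyldimethylsilyl)oxy]-4,8-dimethyl-7-methylidenenon-3-en-1-yl}-3-methyloxiran-2-yl]-3-{[(trifluoromethyl)sulfonyl]oxy}pent-2-enoate | C=C(C[C@@H](O[Si](C)(C)C(C)(C)C)/C(C)=C/CC[C@]1(C)O[C@@H]1CC/C(OS(=O)(=O)C(F)(F)F)=C/C(=O)OC)C(C)C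
F6 | step 2 | tributyl(3-methyl-2-methylidenebutyl)stannane | CCCC[Sn](CCCC)(CCCC)CC(=C)C(C)C
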